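# Proposed synthesis of penithochromone S by a nitrile oxide–alkyne cycloaddition with an isoxazole as masked ring B

## The problem

Penithochromone S (20) is a 5-hydroxy-7-methoxychromone whose C2 carries a nine-carbon chain: a methylene, a secondary carbinol of R configuration (C8 of the nonanoic acid), six further methylenes and a terminal carboxylic acid. The chain is joined to the bicycle by a single bond at C2 of ring B, so the task is the union of a phloroglucinol-type ring A, the three-carbon unit C2–C3–C4 and a chiral aliphatic chain. The only stereocentre lies on an open chain with no neighbouring stereocentre to control it, so it has to be set by a catalyst or a resolution and then carried unchanged. Ring A requires O-7 methylated, O-5 free and the third oxygen built into ring B as O-1; unless the two oxygens flanking C4a are equivalent in the precursor, this costs a regioselective step. The carbinol is β to C2 and thus vinylogously β to the C4 carbonyl, so strong base can cause dehydration to a 2-alkenylchromone or attack C2 and open the pyranone. Enolate chemistry next to a protected C8 oxygen during assembly carries the same elimination risk. The enabling feature is the 1,3-dioxygenation of ring B: the C4 carbonyl carbon and the C2 enol ether carbon are linked through the C3 methine, which is the pattern stored in an isoxazole. A 3-aryl-5-alkylisoxazole of this kind is the adduct of an aryl nitrile oxide and a terminal alkyne, and the alkyne required is the homopropargylic alcohol that already holds the stereocentre.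

## Retrosynthesis

**20 to 19.** Acid 20 is taken back to its methyl ester 19; only the acyl–oxygen bond changes. A methyl ester is preferred to bulkier or hydrogenolysable esters because it is inert to all later reagents, and in a methanolic acid step it can only exchange methyl for methyl. The forward step needs hydroxide to hydrolyse the ester faster than it attacks C2 of ring B.

**19 to 16.** Ring B is opened at O1–C2 and the C4 carbonyl is traced back to a C=N. This leads through bisphenol 18 and its bis-MOM ether 17, a Z-configured β-amino enone, to isoxazole 16, whose N–O bond is the latent link.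
- The neighbouring option is closure of a free 1,3-diketone made by Claisen or Baker–Venkataraman acyl transfer. That would place an enolate two carbons from the C8 oxygen and invite β-elimination.
- The isoxazole stores the same oxidation pattern as an inert aromatic ring and moves all sensitive functionality to the last steps.
- The forward steps need a reduction that cleaves only the N–O bond, then one acid treatment that frees both phenols, closes the pyranone and hydrolyses the C4 iminium.
- Because the two ortho oxygens of ring A are equivalent, either may close, and the 5-OH/7-OMe pattern follows without a selective step.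

**16 to 15 and 14 (key disconnection).** The isoxazole is cut into nitrile oxide 15 and terminal alkyne 14. In chromone numbering this cuts the C3–C4 bond and the bond from oxygen to C2.
- Against cutting C4–C4a (acylation of the arene by a chain-derived acyl unit) or C2–CH2 (aldol-type extension of a 2-methylchromone, which would have to create the stereocentre), this cut divides the molecule into two halves of similar size.
- The coupling is neutral and leaves a stereocentre that was set earlier on a simple chain untouched.
- The C8 hydroxyl is carried free, since nothing in the cycloaddition or the later steps acylates, oxidises or eliminates it. This removes a protection step.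
- The forward reaction needs the 3,5-regiochemistry and a dipole that survives long enough to react with an unactivated alkyne.

**15 to 1.** Nitrile oxide 15 is generated in the flask from hydroximoyl chloride 6, which comes from oxime 5 and aldehyde 4. The formyl carbon is cut from the ring, giving aryllithium 3, which is reached by deprotonating bis-MOM ether 2 between its two acetal oxygens. Ether 2 comes from commercial 5-methoxyresorcinol 1. Electrophilic formylation of 1 itself would favour the unsymmetrical isomer, whereas metalation between the two strongest directing groups targets the symmetrical position. The MOM groups therefore serve as directing groups, as the ortho shields that stabilise the dipole, and as acid-labile phenol protection.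

**14 to 10 and 11.** Alkyne 14 is the C-desilylated form of 13. Cutting the bond between the propargylic methylene and the alkyne carbon of 13 gives (R)-epoxide 10 and lithium acetylide 12, made from ethynyltrimethylsilane 11. This cut is preferred to the adjacent one (propargylation of an aldehyde) because opening at the unsubstituted epoxide carbon does not involve the stereocentre. The forward step needs selectivity for the epoxide over the methyl ester.

**10 to 7.** Epoxide 10 is the slower-reacting enantiomer in a hydrolytic kinetic resolution of racemate 9. Racemate 9 is the epoxide of methyl non-8-enoate 8, the ester of commercial non-8-enoic acid 7. The resolution loses half the material, but at the cheapest stage, and it fixes the only stereocentre with high enantiomeric purity.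

## Roads not taken

Alternative 1: This route cuts C4–C4a and O1–C8a, so that ring A arrives as 3,5-dimethoxybenzyne A1, released by fluoride from silyl triflate A2, and everything else as ynoic acid A3.
- **Forward key step.** The carboxylate adds to the aryne carbon remote from the flanking methoxy group, the aryl anion attacks the acyl carbon, and the liberated phenoxide closes ring B by 6-endo-dig addition to give dimethoxychromone A4.
- **Merits.** Two skeletal bonds and ring B form in one flask, and the heterocycle needs no unmasking. The acyl–oxygen insertion of arynes into carboxylic acids is established for aryl-substituted propiolic acids.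
- **Weak points.** A2 takes several steps to make, whereas 1 is purchased. Regiocontrol depends on a single ortho methoxy group. A3 has acidic propargylic hydrogens next to a β-alkoxy group, so the basic fluoride medium can cause decarboxylation, allene formation or loss of the benzyloxy group. A4 carries a 5-methoxy group that must be cleaved selectively afterwards, and A3 costs a protection and a carboxylation beyond alkyne 14.
- **Comparison.** The ring-B construction is more direct than in the chosen plan, which needs three operations after the coupling. The chosen plan offers in return a neutral coupling that tolerates the free carbinol, an oxygenation pattern fixed by symmetry with no demethylation, and a cheap aryl partner.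

Alternative 2: This route cuts C4a–C8a and builds ring A last, from pyranone A5 in which five of the ten polyketide carbons are masked as a 4-hydroxy-2-pyranone.
- **Forward key step.** A magnesium alkoxide in methanol opens the lactone, the chelated carbanion at the future C4a acylates the ester carbon that becomes C8a, and acid work-up closes ring B to give dihydroxychromone A6.
- **Merits.** The route follows the biosynthetic folding, needs no organometallic arene chemistry, and gives the 5,7-dihydroxy pattern, from which the more acidic 7-OH can be methylated selectively.
- **Weak points.** A5 is a 1,3,5-tricarbonyl array with a β-silyloxy group, and every enolisation in its assembly and in the key step can eliminate the C8 oxygen. Aldol and Claisen folding modes compete. The sequence to A5, followed by methylation and two deprotections, is clearly longer.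
- **Comparison.** The route is attractive for analogues with other ring A patterns. For this target the chosen plan starts from an aromatic ring that already holds the correct oxygens and avoids any enolate near the carbinol.

Alternative 3: This route cuts C8–C8a and C4a–C5 and forms ring A by cycloaddition of bromopyranone A7 with the dioxygenated diene A8, followed by loss of hydrogen bromide and methanol to give chromone A9.
- **Merits.** The 5-hydroxy-7-methoxy pattern is delivered directly by the regiochemistry of the diene, and ring A is made late. In this respect it equals the chosen plan.
- **Weak points.** A 4-pyranone is a vinylogous ester with some aromatic character and is a poor dienophile. The regioselective bromination that gives A7, and the construction of its pyranone from a triketone beside the β-silyloxy group, bring back the elimination risk of Alternative 2. The aromatisation has only quinone and activated-enone precedent.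
- **Comparison.** The chosen plan relies on reactions known for both partners, and its regiochemical question (3,5- versus 3,4-isoxazole) is biased by sterics in the required direction.

Key step: step 10

Assumption: the (R,R)-configured cobalt salen complex is taken to hydrolyse the (S)-oxirane of an unbranched alkyl epoxide and leave the (R)-oxirane, as is usual for this catalyst family; if the pairing were reversed for 9, the (S,S) complex would be used.

## Route

Step 1
Reactants: 1 5-methoxybenzene-1,3-diol (5-methoxyresorcinol)
Product: 2 1-methoxy-3,5-bis(methoxymethoxy)benzene
Conditions: MOMCl, i-Pr2NEt, CH2Cl2, 0 °C to rt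
Reagents that add atoms: chloromethyl methyl ether (MOMCl), COCCl
Why: O-alkylation of both phenols with an α-chloro ether under amine base (MOM protection); the acetals later direct the metalation, shield the dipole and are removed in acid.

Step 2
Reactants: 2 1-methoxy-3,5-bis(methoxymethoxy)benzene
Product: 4 4-methoxy-2,6-bis(methoxymethoxy)benzaldehyde, via aryllithium 3 (not isolated)
Conditions: n-BuLi, TMEDA, THF, 0 °C; DMF, 0 °C to rt; H2O
Reagents that add atoms: N,N-dimethylformamide, CN(C)C=O
Why: Directed ortho-metalation; the hydrogen between the two MOM ethers is flanked by the two strongest coordinating groups of the ring, so lithiation should occur there, and formylation of 3 then gives the symmetrical aldehyde.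

Step 3
Reactants: 4 4-methoxy-2,6-bis(methoxymethoxy)benzaldehyde
Product: 5 (E)-4-methoxy-2,6-bis(methoxymethoxy)benzaldehyde oxime
Conditions: NH2OH·HCl, NaOAc, EtOH/H2O, rt
Reagents that add atoms: hydroxylamine hydrochloride, Cl.NO
Why: Oxime condensation in acetate buffer, mild enough for the MOM acetals; the E-oxime is expected for an aryl aldoxime.

Step 4
Reactants: 5 (E)-4-methoxy-2,6-bis(methoxymethoxy)benzaldehyde oxime
Product: 6 (Z)-N-hydroxy-4-methoxy-2,6-bis(methoxymethoxy)benzenecarboximidoyl chloride
Conditions: NCS (1.05 equiv), DMF, 0 °C to rt
Reagents that add atoms: N-chlorosuccinimide, O=C1CCC(=O)N1Cl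
Why: Chlorination of the aldoxime carbon with NCS in DMF is the standard route to hydroximoyl chlorides; one equivalent at low temperature is used to limit chlorination of the electron-rich ring.

Step 5
Reactants: 7 non-8-enoic acid
Product: 8 methyl non-8-enoate
Conditions: MeOH, H2SO4 (cat.), reflux
Reagents that add atoms: methanol, CO
Why: Fischer esterification; the terminal alkene is inert.

Step 6
Reactants: 8 methyl non-8-enoate
Product: 9 methyl 7-(oxiran-2-yl)heptanoate (racemate)
Conditions: mCPBA, CH2Cl2, 0 °C to rt
Reagents that add atoms: 3-chloroperbenzoic acid (mCPBA), OOC(=O)c1cccc(Cl)c1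
Why: Prilezhaev epoxidation of a monosubstituted alkene; the ester does not react with the peracid.

Step 7
Reactants: 9 methyl 7-(oxiran-2-yl)heptanoate (racemate)
Product: 10 methyl 7-[(2R)-oxiran-2-yl]heptanoate
Conditions: (R,R)-(salen)Co(OAc) (0.5 mol %), H2O (0.55 equiv), THF, 0 °C to rt
Reagents that add atoms: none
Why: Hydrolytic kinetic resolution of a terminal epoxide; the trivalent cobalt complex of the dianion of (R,R)-N,N'-bis(3,5-di-tert-butylsalicylidene)cyclohexane-1,2-diamine should hydrolyse the (S)-epoxide and leave the (R)-epoxide. This catalyst-controlled step sets the only stereocentre of the target, and the diol is removed by chromatography.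

Step 8
Reactants: 10 methyl 7-[(2R)-oxiran-2-yl]heptanoate; 11 ethynyltrimethylsilane
Product: 13 methyl (8R)-8-hydroxy-11-(trimethylsilyl)undec-10-ynoate, via lithium trimethylsilylacetylide 12 (not isolated)
Conditions: 11, n-BuLi, THF, −78 °C; BF3·OEt2; then 10, −78 °C; aq. NH4Cl
Reagents that add atoms: none
Why: BF3-promoted SN2 opening of the epoxide by the acetylide at the unsubstituted carbon; the stereocentre is not a reacting centre and keeps its configuration (the descriptor stays R). Low temperature and a small excess of reagent are intended to spare the methyl ester.

Step 9
Reactants: 13 methyl (8R)-8-hydroxy-11-(trimethylsilyl)undec-10-ynoate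
Product: 14 methyl (8R)-8-hydroxyundec-10-ynoate
Conditions: K2CO3, MeOH, rt
Reagents that add atoms: none
Why: Methoxide-mediated protodesilylation of an alkynylsilane; in methanol the methyl ester can only exchange methyl for methyl.

Step 10
Reactants: 6 (Z)-N-hydroxy-4-methoxy-2,6-bis(methoxymethoxy)benzenecarboximidoyl chloride; 14 methyl (8R)-8-hydroxyundec-10-ynoate
Product: 16 methyl (8R)-8-hydroxy-9-{3-[4-methoxy-2,6-bis(methoxymethoxy)phenyl]-1,2-oxazol-5-yl}nonanoate, via nitrile oxide 15 (not isolated)
Conditions: Et3N (slow addition), toluene, rt then 80 °C
Reagents that add atoms: none
Why: Et3N removes HCl from 6 to give nitrile oxide 15, which adds to the terminal alkyne of 14 in a concerted, asynchronous 1,3-dipolar (Huisgen) cycloaddition; the dipole carbon bonds to the terminal CH and the dipole oxygen to the internal carbon, so the aromatic 1,2-oxazole forms directly without an oxidation. The closest known reaction type is the thermal addition of di-ortho-substituted aryl nitrile oxides to monosubstituted alkynes, which gives 3-aryl-5-alkylisoxazoles. The five-membered ring is closed by an intermolecular (3+2) cycloaddition in which both ring bonds form in one step, not by cyclisation of a tethered chain. No stereocentre is created, and C8, two atoms from the alkyne and not part of any enolisable system, should keep its R configuration under these neutral conditions. The step needs regioselectivity for the 3,5- over the 3,4-disubstituted ring; the larger orbital coefficient at the unsubstituted alkyne carbon and, more strongly here, the clash between the di-ortho-substituted aryl group and the propargylic chain in the other orientation should secure it. It also needs the dipole to survive a slow reaction with an unactivated alkyne; the two ortho MOM ethers shield the nitrile oxide carbon against furoxan formation, and slow addition of base keeps its concentration low. The free secondary alcohol and the ester are not expected to react with the dipole.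

Step 11
Reactants: 16 methyl (8R)-8-hydroxy-9-{3-[4-methoxy-2,6-bis(methoxymethoxy)phenyl]-1,2-oxazol-5-yl}nonanoate
Product: 17 methyl (8R,11Z)-12-amino-8-hydroxy-12-[4-methoxy-2,6-bis(methoxymethoxy)phenyl]-10-oxododec-11-enoate
Conditions: Mo(CO)6, H2O, MeCN, 80 °C
Reagents that add atoms: none
Why: Reductive cleavage of the isoxazole N–O bond by zerovalent molybdenum with water as hydrogen source, a known route from 3,5-disubstituted isoxazoles to β-amino enones; the Z vinylogous amide is held by an N–H···O hydrogen bond, and ester, acetals and alcohol are untouched.

Step 12
Reactants: 17 methyl (8R,11Z)-12-amino-8-hydroxy-12-[4-methoxy-2,6-bis(methoxymethoxy)phenyl]-10-oxododec-11-enoate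
Product: 19 methyl (8R)-8-hydroxy-9-(5-hydroxy-7-methoxy-4-oxo-4H-chromen-2-yl)nonanoate, via bisphenol enaminone 18 (not isolated)
Conditions: 2 M aq. HCl, MeOH, 50 °C
Reagents that add atoms: water, O
Why: Acidic methanolysis removes both MOM groups, which are trapped as the dimethyl acetal and so kept away from the electron-rich ring; a phenol of 18 then adds to the C10 ketone (6-exo-trig), water is lost, and the C4 iminium is hydrolysed with loss of ammonia, as known for reduced 3-(2-hydroxyaryl)isoxazoles. Prior hydrolysis of the enaminone to the 1,3-diketone leads to the same chromone, and the two phenols are equivalent, so only one product is possible.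

Step 13
Reactants: 19 methyl (8R)-8-hydroxy-9-(5-hydroxy-7-methoxy-4-oxo-4H-chromen-2-yl)nonanoate
Product: 20 (8R)-8-hydroxy-9-(5-hydroxy-7-methoxy-4-oxo-4H-chromen-2-yl)nonanoic acid (penithochromone S)
Conditions: LiOH, THF/H2O, 0 °C to rt; then 1 M HCl to pH 3
Reagents that add atoms: lithium hydroxide, [Li+].[OH-]
Why: Saponification of an unhindered methyl ester at low temperature; the 5-phenoxide formed under these conditions lowers the electrophilicity of the pyranone, and the stereocentre is not enolisable.

## Compound list

1 | 5-methoxybenzene-1,3-diol (5-methoxyresorcinol) | COc1cc(O)cc(O)c1 | starting material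
2 | 1-methoxy-3,5-bis(methoxymethoxy)benzene | COCOc1cc(OC)cc(OCOC)c1 | intermediate
3 | [4-methoxy-2,6-bis(methoxymethoxy)phenyl]lithium | [Li]c1c(OCOC)cc(OC)cc1OCOC | intermediate (not isolated)
4 | 4-methoxy-2,6-bis(methoxymethoxy)benzaldehyde | COCOc1cc(OC)cc(OCOC)c1C=O | intermediate
5 | (E)-4-methoxy-2,6-bis(methoxymethoxy)benzaldehyde oxime | COCOc1cc(OC)cc(OCOC)c1/C=N/O | intermediate
6 | (Z)-N-hydroxy-4-methoxy-2,6-bis(methoxymethoxy)benzenecarboximidoyl chloride | COCOc1cc(OC)cc(OCOC)c1/C(Cl)=N/O | intermediate
7 | non-8-enoic acid | C=CCCCCCCC(=O)O | starting material
8 | methyl non-8-enoate | C=CCCCCCCC(=O)OC | intermediate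
9 | methyl 7-(oxiran-2-yl)heptanoate (racemate) | COC(=O)CCCCCCC1CO1 | intermediate
10 | methyl 7-[(2R)-oxiran-2-yl]heptanoate | COC(=O)CCCCCC[C@@H]1CO1 | intermediate
11 | ethynyltrimethylsilane | C#C[Si](C)(C)C | starting material
12 | lithium (trimethylsilyl)acetylide | [Li]C#C[Si](C)(C)C | intermediate (not isolated)
13 | methyl (8R)-8-hydroxy-11-(trimethylsilyl)undec-10-ynoate | C[Si](C)(C)C#CC[C@H](O)CCCCCCC(=O)OC | intermediate
14 | methyl (8R)-8-hydroxyundec-10-ynoate | C#CC[C@H](O)CCCCCCC(=O)OC | intermediate
15 | 4-methoxy-2,6-bis(methoxymethoxy)benzonitrile oxide | COCOc1cc(OC)cc(OCOC)c1C#[N+][O-] | intermediate (not isolated)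
16 | methyl (8R)-8-hydroxy-9-{3-[4-methoxy-2,6-bis(methoxymethoxy)phenyl]-1,2-oxazol-5-yl}nonanoate | COCOc1cc(OC)cc(OCOC)c1-c1cc(C[C@H](O)CCCCCCC(=O)OC)on1 | intermediate
17 | methyl (8R,11Z)-12-amino-8-hydroxy-12-[4-methoxy-2,6-bis(methoxymethoxy)phenyl]-10-oxododec-11-enoate | COCOc1cc(OC)cc(OCOC)c1/C(N)=C/C(=O)C[C@H](O)CCCCCCC(=O)OC | intermediate
18 | methyl (8R,11Z)-12-amino-12-(2,6-dihydroxy-4-methoxyphenyl)-8-hydroxy-10-oxododec-11-enoate | COc1cc(O)c(/C(N)=C/C(=O)C[C@H](O)CCCCCCC(=O)OC)c(O)c1 | intermediate (not isolated)
19 | methyl (8R)-8-hydroxy-9-(5-hydroxy-7-methoxy-4-oxo-4H-chromen-2-yl)nonanoate | COc1cc(O)c2c(=O)cc(C[C@H](O)CCCCCCC(=O)OC)oc2c1 | intermediate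
20 | (8R)-8-hydroxy-9-(5-hydroxy-7-methoxy-4-oxo-4H-chromen-2-yl)nonanoic acid (penithochromone S) | COc1cc(O)c2c(=O)cc(C[C@H](O)CCCCCCC(=O)O)oc2c1 | target

## Step count and least certain steps

Total step count: 13. Longest linear sequence: 9 steps (7 to 20, steps 5 to 13); the aryl branch (1 to 6) adds 4 steps before the convergence in step 10.

**Step 10 (key step).**
- Risk: The hindered dipole may add only slowly to the unactivated alkyne. Prolonged heating could then let it rearrange to the isocyanate or dimerise, and some 3,4-regioisomer could form.
- Fallback: This makes the same C–C bond by carbonyl addition and omits the isoxazole. It sets out from aldehyde 4 and alkyne 14. Zn(OTf)2 and Et3N would generate the zinc acetylide of 14 in the presence of its ester and add it to 4, giving the propargylic alcohol methyl (8R)-8,12-dihydroxy-12-[4-methoxy-2,6-bis(methoxymethoxy)phenyl]dodec-10-ynoate F1 as a mixture of C12 epimers. MnO2, which oxidises only the benzylic–propargylic carbinol, would give the ynone methyl (8R)-8-hydroxy-12-[4-methoxy-2,6-bis(methoxymethoxy)phenyl]-12-oxododec-10-ynoate F2. Methanolic HCl would remove the MOM groups and let a phenol add 6-endo-dig to the ynone. The fallback comes back to the route at 19.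

**Step 8.**
- Risk: The BF3-activated alkynyl species may also attack the methyl ester, giving an ynone, or the Lewis acid may cause rearrangement of the epoxide. The ester is six carbons away but not otherwise protected.
- Fallback: This sets out from alkene ester 8. Ozonolysis with reductive work-up would give the aldehyde methyl 8-oxooctanoate F3. An enantioselective propargylation with allenylboronic acid pinacol ester, catalysed by the antipode of a hindered binaphthyl phosphoric acid that delivers the (R)-carbinol, would give the free alkyne directly. The fallback comes back to the route at 14. It is shorter, but its enantioselectivity with unbranched aliphatic aldehydes is less assured than that of the resolution.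

**Step 2.**
- Risk: Lithiation may occur in part at the positions flanked by one MOM ether and the methoxy group, giving the unsymmetrical aldehyde.
- Fallback: This does not start from a compound of the route. It replaces 1, 2 and 3 by commercial 2,4,6-trihydroxybenzaldehyde F4, in which the formyl group already sits between two oxygens. One equivalent of MeI with K2CO3 should methylate the 4-hydroxyl, the only one not hydrogen-bonded to the aldehyde, giving 2,6-dihydroxy-4-methoxybenzaldehyde F5. NaH and MOMCl in DMF would then protect both chelated phenols. The fallback comes back to the route at 4.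

**Step 4.**
- Risk: Electrophilic chlorination of the very electron-rich ring, at the positions flanked by methoxy and MOM ether, may compete with chlorination of the oxime carbon.
- Fallback: This sets out from oxime 5 and alkyne 14 and uses no halogen. The hypervalent iodine reagent PhI(OAc)2 in methanol would oxidise 5 directly to nitrile oxide 15 in the presence of 14. The fallback comes back to the route at 16 and forms no compound outside the compound list (entry F0).

**Step 13.**
- Risk: Hydroxide may attack C2 and open the pyranone, or base may eliminate the C8 hydroxyl through the vinylogous enolate.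
- Fallback: This moves the hydrolysis to a stage where no chromone is present. It sets out from isoxazole 16. LiOH would give (8R)-8-hydroxy-9-{3-[4-methoxy-2,6-bis(methoxymethoxy)phenyl]-1,2-oxazol-5-yl}nonanoic acid F6, since a 3,5-disubstituted isoxazole is stable to base. Mo(CO)6 and water would give (8R,11Z)-12-amino-8-hydroxy-12-[4-methoxy-2,6-bis(methoxymethoxy)phenyl]-10-oxododec-11-enoic acid F7. Aqueous HCl in THF, without alcohol, would remove the MOM groups and close the chromone. The fallback comes back to the route at 20.

## Further compounds

F1 | step 10 | methyl (8R)-8,12-dihydroxy-12-[4-methoxy-2,6-bis(methoxymethoxy)phenyl]dodec-10-ynoate (both C12 epimers) | COCOc1cc(OC)cc(OCOC)c1C(O)C#CC[C@H](O)CCCCCCC(=O)OC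
F2 | step 10 | methyl (8R)-8-hydroxy-12-[4-methoxy-2,6-bis(methoxymethoxy)phenyl]-12-oxododec-10-ynoate | COCOc1cc(OC)cc(OCOC)c1C(=O)C#CC[C@H](O)CCCCCCC(=O)OC
F3 | step 8 | methyl 8-oxooctanoate | COC(=O)CCCCCCC=O
F4 | step 2 | 2,4,6-trihydroxybenzaldehyde | O=Cc1c(O)cc(O)cc1O
F5 | step 2 | 2,6-dihydroxy-4-methoxybenzaldehyde | COc1cc(O)c(C=O)c(O)c1
F0 | step 4 | none | none
F6 | step 13 | (8R)-8-hydroxy-9-{3-[4-methoxy-2,6-bis(methoxymethoxy)phenyl]-1,2-oxazol-5-yl}nonanoic acid | COCOc1cc(OC)cc(OCOC)c1-c1cc(C[C@H](O)CCCCCCC(=O)O)on1
F7 | step 13 | (8R,11Z)-12-amino-8-hydroxy-12-[4-methoxy-2,6-bis(methoxymethoxy)phenyl]-10-oxododec-11-enoic acid | COCOc1cc(OC)cc(OCOC)c1/C(N)=C/C(=O)C[C@H](O)CCCCCCC(=O)O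
A1 | alternative 1 | 3,5-dimethoxybenzyne | COC1=CC(OC)=CC#C1
A2 | alternative 1 | 3,5-dimethoxy-2-(trimethylsilyl)phenyl trifluoromethanesulfonate | COc1cc(OC)c([Si](C)(C)C)c(OS(=O)(=O)C(F)(F)F)c1
A3 | alternative 1 | (5R)-5-(benzyloxy)-12-methoxy-12-oxododec-2-ynoic acid | OC(=O)C#CC[C@H](OCc1ccccc1)CCCCCCC(=O)OC
A4 | alternative 1 | methyl (8R)-8-(benzyloxy)-9-(5,7-dimethoxy-4-oxo-4H-chromen-2-yl)nonanoate | COc1cc(OC)c2c(=O)cc(C[C@H](OCc3ccccc3)CCCCCCC(=O)OC)oc2c1
A5 | alternative 2 | tert-butyl (8R)-8-(tert-butyldimethylsilyloxy)-13-(4-hydroxy-2-oxo-2H-pyran-6-yl)-10,12-dioxotridecanoate | O=c1cc(O)cc(CC(=O)CC(=O)C[C@H](O[Si](C)(C)C(C)(C)C)CCCCCCC(=O)OC(C)(C)C)o1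
A6 | alternative 2 | tert-butyl (8R)-8-(tert-butyldimethylsilyloxy)-9-(5,7-dihydroxy-4-oxo-4H-chromen-2-yl)nonanoate | Oc1cc(O)c2c(=O)cc(C[C@H](O[Si](C)(C)C(C)(C)C)CCCCCCC(=O)OC(C)(C)C)oc2c1
A7 | alternative 3 | methyl (8R)-9-(5-bromo-4-oxo-4H-pyran-2-yl)-8-(tert-butyldimethylsilyloxy)nonanoate | O=c1cc(C[C@H](O[Si](C)(C)C(C)(C)C)CCCCCCC(=O)OC)occ1Br
A8 | alternative 3 | 1,3-dimethoxy-1-(trimethylsilyloxy)buta-1,3-diene | C=C(OC)C=C(OC)O[Si](C)(C)C
A9 | alternative 3 | methyl (8R)-8-(tert-butyldimethylsilyloxy)-9-(5-hydroxy-7-methoxy-4-oxo-4H-chromen-2-yl)nonanoate | COc1cc(O)c2c(=O)cc(C[C@H](O[Si](C)(C)C(C)(C)C)CCCCCCC(=O)OC)oc2c1
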